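**Plan**
1. Retrosynthesis first cuts the five O–benzyl bonds and the 3-O–methyl bond, then returns the C2=C3 double bond to a 3-hydroxychroman-4-one.
2. The central cut removes C2–C1′ and C3–O together. In the target the aryl ring sits on C2 and an oxygen on C3, the two neighbouring carbons of the O1–C2=C3–C4=O enone of ring C, so both can be delivered across the C2=C3 bond of a chromone that carries ring A only.
3. That chromone goes back to a 2-hydroxyacetophenone (C2 from a formamide acetal) whose two methoxy groups come from C–Br bonds; the aryl donor goes back to a bromopyrogallol ether.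
4. Forward: ring A is bought as phloroacetophenone and fully substituted, ring C is closed in step 4, ring B is attached and C3 oxygenated in step 8, then the oxidation level and protecting groups are adjusted.
5. Stereochemistry: C2 and C3 of the step-8 product form racemic and trans (oxidant anti to the C2 aryl group), and both centres are flattened in step 9.

Key step: step 8

Remark: the target has no stereogenic element, so the requested single stereoisomer is the achiral compound itself and no absolute control is needed; dimethyldioxirane 12 is assumed to be used as a titrated acetone solution made from acetone and Oxone.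

**Route**

Step 1
Reactants: 1 1-(2,4,6-trihydroxyphenyl)ethan-1-one
Product: 2 1-[2,4-bis(benzyloxy)-6-hydroxyphenyl]ethan-1-one
Conditions: BnBr (2.1 equiv), K2CO3 (2.2 equiv), DMF, 0 °C → rt
Reagents that add atoms: benzyl bromide, BrCc1ccccc1
Why: Williamson etherification should stop after two benzylations because the remaining ortho hydroxyl is hydrogen-bonded to the acetyl carbonyl and is the least nucleophilic oxygen.

Step 2
Reactants: 2 1-[2,4-bis(benzyloxy)-6-hydroxyphenyl]ethan-1-one
Product: 3 1-[2,4-bis(benzyloxy)-3,5-dibromo-6-hydroxyphenyl]ethan-1-one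
Conditions: NBS (2.1 equiv), MeCN/CH2Cl2, 0 °C → rt, dark
Reagents that add atoms: N-bromosuccinimide, O=C1CCC(=O)N1Br
Why: Electrophilic aromatic bromination should take the only two free ring positions, each activated by three oxygen substituents, and fills ring A completely.

Step 3
Reactants: 3 1-[2,4-bis(benzyloxy)-3,5-dibromo-6-hydroxyphenyl]ethan-1-one
Product: 4 1-[2,4-bis(benzyloxy)-6-hydroxy-3,5-dimethoxyphenyl]ethan-1-one
Conditions: NaOMe (8 equiv, 25% in MeOH), CuBr (0.3 equiv), DMF, 110 °C, Ar; then aq. HCl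
Reagents that add atoms: sodium methoxide, C[O-].[Na+]
Why: Ullmann-type copper-catalysed methoxylation of aryl bromides is established for ortho-oxygenated bromophenols and bromoaryl ketones, and benzyl ethers are inert to hot methoxide.

Step 4
Reactants: 4 1-[2,4-bis(benzyloxy)-6-hydroxy-3,5-dimethoxyphenyl]ethan-1-one; 5 N,N-dimethylformamide dimethyl acetal
Product: 7 5,7-bis(benzyloxy)-6,8-dimethoxy-4H-chromen-4-one, via enaminone 6 (not isolated)
Conditions: 5 (3 equiv), toluene, 100 °C; evaporate; AcOH, 60 °C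
Reagents that add atoms: N,N-dimethylformamide dimethyl acetal 5, COC(OC)N(C)C (supplies C2 of the chromone)
Why: Condensation of the methyl ketone with the formamide acetal gives the enaminone, and acid-promoted addition of the ortho phenol with loss of dimethylamine closes the pyranone (enaminone chromone synthesis).

Step 5
Reactants: 8 5-bromo-1,2,3-trimethoxybenzene
Product: 9 5-bromobenzene-1,2,3-triol
Conditions: BBr3 (3.5 equiv), CH2Cl2, −78 °C → rt; H2O, 0 °C
Reagents that add atoms: none
Why: Boron tribromide cleavage of aryl methyl ethers should remove all three methyl groups and leave the aryl bromide untouched.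

Step 6
Reactants: 9 5-bromobenzene-1,2,3-triol
Product: 10 1,2,3-tris(benzyloxy)-5-bromobenzene
Conditions: BnBr (3.5 equiv), K2CO3, DMF, 60 °C, Ar
Reagents that add atoms: benzyl bromide, BrCc1ccccc1
Why: Exhaustive Williamson benzylation under inert gas protects the air-sensitive pyrogallol with the same group used on ring A, so one final hydrogenolysis serves both rings.

Step 7
Reactants: 10 1,2,3-tris(benzyloxy)-5-bromobenzene
Product: 11 [3,4,5-tris(benzyloxy)phenyl]magnesium bromide
Conditions: Mg turnings (I2-activated), THF, 50 °C; solution titrated and used directly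
Reagents that add atoms: magnesium, [Mg]
Why: Grignard formation by magnesium insertion into the aryl C–Br bond is compatible with aryl benzyl ethers and gives the aryl donor for step 8.

Step 8
Reactants: 7 5,7-bis(benzyloxy)-6,8-dimethoxy-4H-chromen-4-one; 11 [3,4,5-tris(benzyloxy)phenyl]magnesium bromide; 12 dimethyldioxirane
Product: 17 rac-(2R,3R)-5,7-bis(benzyloxy)-3-hydroxy-6,8-dimethoxy-2-[3,4,5-tris(benzyloxy)phenyl]chroman-4-one (trans racemate), via arylcopper reagent 13 (not isolated), via silyl enol ether 14 (not isolated), via silyloxy epoxide 15 (not isolated), via 3-silyloxyflavanone 16 (not isolated)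
Conditions: 11 (1.5 equiv), CuI·2LiCl (1.5 equiv), THF, −40 °C; TMSCl (3 equiv), then 7, −78 → −20 °C; Et3N, pentane, Celite filtration under Ar, concentrate; 12 (2 equiv, ca. 0.08 M in acetone), CH2Cl2, −78 → 0 °C; 1 M HCl, THF, 0 °C
Reagents that add atoms: dimethyldioxirane 12, CC1(C)OO1 (the 3-oxygen); chlorotrimethylsilane, C[Si](C)(C)Cl, and copper(I) iodide, [Cu]I (atoms held only in intermediates 13–16)
Why: Transmetalation of 11 gives arylcopper 13, which with TMSCl transfers its aryl group to C2 of the chromone enone while the enolate oxygen is silylated to the 4-silyloxy-2H-chromene 14; dimethyldioxirane then epoxidises the C3=C4 enol ether to 15, the oxirane opens with 1,4-silyl shift to the 3-silyloxy ketone 16, and dilute acid frees the hydroxyl. The closest known reactions are the chlorosilane-accelerated copper-mediated conjugate addition of Grignard reagents to chromones and the Rubottom oxidation of chromanone silyl enol ethers with dimethyldioxirane, here telescoped without isolating 14. No ring is closed: two bonds, C2–C1′ and C3–O, are made across the existing pyranone. C2 forms without facial bias (racemic) and C3 is set relative to it because the dioxirane approaches the enol ether face opposite the C2 aryl group, giving the trans arrangement; both centres disappear in step 9, so the diastereomer outcome does not affect the route. The step needs 1,4- instead of 1,2-addition and oxidation at C3 only: the soft arylcopper/TMSCl pair attacks C2, the sole β-carbon of the only acceptor, ring A has no free C–H position, and the silyl enol ether is by far the most electron-rich alkene, so benzyl ethers and the trialkoxyphenyl ring should be spared at low temperature.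

Step 9
Reactants: 17 rac-(2R,3R)-5,7-bis(benzyloxy)-3-hydroxy-6,8-dimethoxy-2-[3,4,5-tris(benzyloxy)phenyl]chroman-4-one
Product: 18 5,7-bis(benzyloxy)-3-hydroxy-6,8-dimethoxy-2-[3,4,5-tris(benzyloxy)phenyl]-4H-chromen-4-one
Conditions: I2 (1.2 equiv), KOAc (5 equiv), AcOH, 90 °C
Reagents that add atoms: none
Why: Iodine-mediated dehydrogenation of a dihydroflavonol (enolisation, iodination, loss of HI buffered by acetate) should give the aromatic pyranone and erases both stereocentres.

Step 10
Reactants: 18 5,7-bis(benzyloxy)-3-hydroxy-6,8-dimethoxy-2-[3,4,5-tris(benzyloxy)phenyl]-4H-chromen-4-one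
Product: 19 5,7-bis(benzyloxy)-3,6,8-trimethoxy-2-[3,4,5-tris(benzyloxy)phenyl]-4H-chromen-4-one
Conditions: MeI (3 equiv), K2CO3, acetone, reflux
Reagents that add atoms: iodomethane, CI
Why: Williamson O-methylation meets a single free hydroxyl, the acidic enolic 3-OH, so no selectivity question arises.

Step 11
Reactants: 19 5,7-bis(benzyloxy)-3,6,8-trimethoxy-2-[3,4,5-tris(benzyloxy)phenyl]-4H-chromen-4-one
Product: 20 5,7,3′,4′,5′-pentahydroxy-3,6,8-trimethoxyflavone
Conditions: H2 (1 atm), 10% Pd/C, THF/MeOH, rt; work-up under Ar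
Reagents that add atoms: none
Why: Catalytic hydrogenolysis should cleave all five aryl benzyl ethers while the methyl ethers and the flavone C2=C3 bond stay intact under these mild conditions.

**Compound list**
1 | 1-(2,4,6-trihydroxyphenyl)ethan-1-one (2′,4′,6′-trihydroxyacetophenone) | CC(=O)c1c(O)cc(O)cc1O | starting material
2 | 1-[2,4-bis(benzyloxy)-6-hydroxyphenyl]ethan-1-one | CC(=O)c1c(O)cc(OCc2ccccc2)cc1OCc1ccccc1 | intermediate
3 | 1-[2,4-bis(benzyloxy)-3,5-dibromo-6-hydroxyphenyl]ethan-1-one | CC(=O)c1c(O)c(Br)c(OCc2ccccc2)c(Br)c1OCc1ccccc1 | intermediate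
4 | 1-[2,4-bis(benzyloxy)-6-hydroxy-3,5-dimethoxyphenyl]ethan-1-one | CC(=O)c1c(O)c(OC)c(OCc2ccccc2)c(OC)c1OCc1ccccc1 | intermediate
5 | N,N-dimethylformamide dimethyl acetal | COC(OC)N(C)C | starting material
6 | (E)-1-[2,4-bis(benzyloxy)-6-hydroxy-3,5-dimethoxyphenyl]-3-(dimethylamino)prop-2-en-1-one | CN(C)/C=C/C(=O)c1c(O)c(OC)c(OCc2ccccc2)c(OC)c1OCc1ccccc1 | intermediate (not isolated)
7 | 5,7-bis(benzyloxy)-6,8-dimethoxy-4H-chromen-4-one | O=c1ccoc2c(OC)c(OCc3ccccc3)c(OC)c(OCc3ccccc3)c12 | intermediate (key-step precursor)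
8 | 5-bromo-1,2,3-trimethoxybenzene | COc1cc(Br)cc(OC)c1OC | starting material
9 | 5-bromobenzene-1,2,3-triol | Oc1cc(Br)cc(O)c1O | intermediate
10 | 1,2,3-tris(benzyloxy)-5-bromobenzene | Brc1cc(OCc2ccccc2)c(OCc2ccccc2)c(OCc2ccccc2)c1 | intermediate
11 | [3,4,5-tris(benzyloxy)phenyl]magnesium bromide (THF solution) | Br[Mg]c1cc(OCc2ccccc2)c(OCc2ccccc2)c(OCc2ccccc2)c1 | intermediate (key-step precursor)
12 | dimethyldioxirane (acetone solution from acetone and Oxone) | CC1(C)OO1 | starting material (reagent)
13 | [3,4,5-tris(benzyloxy)phenyl]copper (as its magnesium/lithium halide complex) | [Cu]c1cc(OCc2ccccc2)c(OCc2ccccc2)c(OCc2ccccc2)c1 | intermediate (not isolated)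
14 | rac-{[5,7-bis(benzyloxy)-6,8-dimethoxy-2-[3,4,5-tris(benzyloxy)phenyl]-2H-chromen-4-yl]oxy}trimethylsilane ((2S) enantiomer drawn) | c1c(OCc2ccccc2)c(OCc2ccccc2)c(OCc2ccccc2)cc1[C@@H]1C=C(O[Si](C)(C)C)c2c(OCc3ccccc3)c(OC)c(OCc3ccccc3)c(OC)c2O1 | intermediate (not isolated)
15 | rac-5,7-bis(benzyloxy)-3,4-epoxy-6,8-dimethoxy-2-[3,4,5-tris(benzyloxy)phenyl]-4-(trimethylsilyloxy)chromane, oxirane oxygen trans to the 2-aryl group (enantiomer derived from drawn 14) | c1c(OCc2ccccc2)c(OCc2ccccc2)c(OCc2ccccc2)cc1[C@@H]1[C@H]2O[C@@]2(O[Si](C)(C)C)c3c(OCc4ccccc4)c(OC)c(OCc4ccccc4)c(OC)c3O1 | intermediate (not isolated)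
16 | rac-(2R,3R)-5,7-bis(benzyloxy)-6,8-dimethoxy-2-[3,4,5-tris(benzyloxy)phenyl]-3-(trimethylsilyloxy)chroman-4-one | c1c(OCc2ccccc2)c(OCc2ccccc2)c(OCc2ccccc2)cc1[C@@H]1[C@@H](O[Si](C)(C)C)C(=O)c2c(OCc3ccccc3)c(OC)c(OCc3ccccc3)c(OC)c2O1 | intermediate (not isolated)
17 | rac-(2R,3R)-5,7-bis(benzyloxy)-3-hydroxy-6,8-dimethoxy-2-[3,4,5-tris(benzyloxy)phenyl]chroman-4-one (trans; one enantiomer drawn) | c1c(OCc2ccccc2)c(OCc2ccccc2)c(OCc2ccccc2)cc1[C@@H]1[C@@H](O)C(=O)c2c(OCc3ccccc3)c(OC)c(OCc3ccccc3)c(OC)c2O1 | intermediate (key-step product)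
18 | 5,7-bis(benzyloxy)-3-hydroxy-6,8-dimethoxy-2-[3,4,5-tris(benzyloxy)phenyl]-4H-chromen-4-one | O=c1c(O)c(-c2cc(OCc3ccccc3)c(OCc3ccccc3)c(OCc3ccccc3)c2)oc2c(OC)c(OCc3ccccc3)c(OC)c(OCc3ccccc3)c12 | intermediate
19 | 5,7-bis(benzyloxy)-3,6,8-trimethoxy-2-[3,4,5-tris(benzyloxy)phenyl]-4H-chromen-4-one | COc1c(-c2cc(OCc3ccccc3)c(OCc3ccccc3)c(OCc3ccccc3)c2)oc2c(OC)c(OCc3ccccc3)c(OC)c(OCc3ccccc3)c2c1=O | intermediate
20 | 5,7,3′,4′,5′-pentahydroxy-3,6,8-trimethoxyflavone | COc1c(O)c(OC)c2oc(-c3cc(O)c(O)c(O)c3)c(OC)c(=O)c2c1O | target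

**Count**
Total steps: 11. Longest linear sequence: 8 steps (steps 1, 2, 3, 4, 8, 9, 10, 11 from compound 1); the ring-B branch (steps 5–7) joins at step 8.

**Steps most likely to fail**

Step 8. Arylcopper transfer to the doubly alkoxy-donated, weakly electrophilic chromone may be slow or give way to carbonyl attack. The silyl enol ether may hydrolyse during the solvent switch, and residual copper and organometallic may consume the dioxirane, so that plain flavanone forms instead of the hydroxylated product. The fallback sets out from 11 and 7 and returns at 18. It changes both bond formations: aryl transfer by palladium/boron and oxygenation by alkene epoxidation at the flavone level. Grignard 11 would be quenched with trimethyl borate and hydrolysed with aqueous HCl to [3,4,5-tris(benzyloxy)phenyl]boronic acid F1. Pd(II) trifluoroacetate/2,2′-bipyridine-catalysed conjugate addition of F1 to chromone 7 in an aqueous medium should give rac-5,7-bis(benzyloxy)-6,8-dimethoxy-2-[3,4,5-tris(benzyloxy)phenyl]chroman-4-one F2. Catalytic iodine in DMSO at 120 °C should dehydrogenate it to 5,7-bis(benzyloxy)-6,8-dimethoxy-2-[3,4,5-tris(benzyloxy)phenyl]-4H-chromen-4-one F3. Dioxirane 12 should then epoxidise the C2=C3 bond to rac-5,7-bis(benzyloxy)-2,3-epoxy-6,8-dimethoxy-2-[3,4,5-tris(benzyloxy)phenyl]chroman-4-one F4, which is expected to isomerise with catalytic p-TsOH to flavonol 18.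

Step 3. Substitution may stall or reductive loss of bromine may compete, especially at the bromide flanked by two bulky benzyloxy groups. The fallback sets out from 1 and returns at 4. It reverses the order of oxygenation and protection so that both C–Br bonds sit next to copper-binding phenoxides. Compound 1 would be dibrominated (NBS, MeCN) to 1-(3,5-dibromo-2,4,6-trihydroxyphenyl)ethan-1-one F5. Copper-catalysed methoxylation of the free triphenol (NaOMe, CuBr, DMF/MeOH) should give 1-(2,4,6-trihydroxy-3,5-dimethoxyphenyl)ethan-1-one F6. Dibenzylation as in step 1 (BnBr, K2CO3, DMF), again sparing the chelated hydroxyl, should deliver 4.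

Step 9. In hot buffered acetic acid the peri 5-O-benzyl group may be lost or the dehydrogenation may remain incomplete. The fallback sets out from 17 and returns at 18. It replaces halogenative dehydrogenation by oxidation of the carbinol: Swern oxidation ((COCl)2, DMSO, Et3N, CH2Cl2, −78 °C → rt) should give rac-5,7-bis(benzyloxy)-6,8-dimethoxy-2-[3,4,5-tris(benzyloxy)phenyl]chromane-3,4-dione F7, whose C2–H enolises under the amine base to the aromatic flavonol 18.

**Further compounds**
F1 | step 8 | [3,4,5-tris(benzyloxy)phenyl]boronic acid | OB(O)c1cc(OCc2ccccc2)c(OCc2ccccc2)c(OCc2ccccc2)c1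
F2 | step 8 | rac-5,7-bis(benzyloxy)-6,8-dimethoxy-2-[3,4,5-tris(benzyloxy)phenyl]chroman-4-one ((2S) enantiomer drawn) | c1c(OCc2ccccc2)c(OCc2ccccc2)c(OCc2ccccc2)cc1[C@@H]1CC(=O)c2c(OCc3ccccc3)c(OC)c(OCc3ccccc3)c(OC)c2O1
F3 | step 8 | 5,7-bis(benzyloxy)-6,8-dimethoxy-2-[3,4,5-tris(benzyloxy)phenyl]-4H-chromen-4-one | O=c1cc(-c2cc(OCc3ccccc3)c(OCc3ccccc3)c(OCc3ccccc3)c2)oc2c(OC)c(OCc3ccccc3)c(OC)c(OCc3ccccc3)c12
F4 | step 8 | rac-5,7-bis(benzyloxy)-2,3-epoxy-6,8-dimethoxy-2-[3,4,5-tris(benzyloxy)phenyl]chroman-4-one (cis-fused oxirane; one enantiomer drawn) | O=C1[C@@H]2O[C@]2(c2cc(OCc3ccccc3)c(OCc3ccccc3)c(OCc3ccccc3)c2)Oc2c(OC)c(OCc3ccccc3)c(OC)c(OCc3ccccc3)c12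
F5 | step 3 | 1-(3,5-dibromo-2,4,6-trihydroxyphenyl)ethan-1-one | CC(=O)c1c(O)c(Br)c(O)c(Br)c1O
F6 | step 3 | 1-(2,4,6-trihydroxy-3,5-dimethoxyphenyl)ethan-1-one | CC(=O)c1c(O)c(OC)c(O)c(OC)c1O
F7 | step 9 | rac-5,7-bis(benzyloxy)-6,8-dimethoxy-2-[3,4,5-tris(benzyloxy)phenyl]chromane-3,4-dione ((2R) enantiomer drawn) | c1c(OCc2ccccc2)c(OCc2ccccc2)c(OCc2ccccc2)cc1[C@@H]1C(=O)C(=O)c2c(OCc3ccccc3)c(OC)c(OCc3ccccc3)c(OC)c2O1
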